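## Structural features

The target is a diaryl ether of two benzene rings and no other ring. Ring A is a benzoic acid (C1) with a methoxy group at C2, the (1R)-1,3-dihydroxy-3-methylbutyl chain at C3 and the aryloxy oxygen at C6. Ring B (C1' on the ether oxygen) has a phenolic hydroxyl at C2', a methyl group at C4' and a hydroxymethyl group at C6'. Ring A is therefore substituted at four adjacent positions, and the ether oxygen has two ortho neighbours on each ring, so both the diaryl ether bond and the carboxyl group are sterically crowded. The only stereocentre is the benzylic carbinol carbon Cα on C3 (R); it has no stereogenic neighbour, so its configuration must come from a reagent or catalyst. The fragile points are: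

- the secondary benzylic alcohol, activated towards ionisation by the ortho methoxy and para aryloxy groups and placed 1,3 to a tertiary alcohol, so acid must be avoided;
- the benzylic C–O bonds, which can be hydrogenolysed;
- the 2'-hydroxy diaryl ether next to an acyl-bearing ring, where a phenoxide or alkoxide under strong base could cause a Smiles-type aryl shift.

The difficulty lies in assembling four adjacent substituents on ring A plus one isolated stereocentre while keeping the last steps close to neutral. The key step exploits the fact that Cα is both the atom bonded to C3 and an oxygen-bearing carbon: the unit O–Cα–CH2–C(CH3)2–OH is the skeleton of 3-methylbutane-1,3-diol, whose primary carbinol carbon can be made into a chiral carbenoid, inserted into the C3–B bond of a ring A boronate and then oxidised at boron.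

## Logic of the disconnections

**23 to 22.** The two O–CH2Ph bonds (phenol ether on ring B, ester on C1) are cut last. Hydrogenolysis is neutral and independent of the crowding around the carboxyl group, so no hydrolysis of a di-ortho-substituted benzoate is needed and the free 2'-phenol never meets base. The forward step must stop before the benzylic C–OH bonds are reduced.

**22 to 21.** Both Si–O bonds (primary ether on ring B, tertiary ether on the chain) are cut together. One fluoride step then removes both groups, and the product is still a neutral, easily purified ester. The forward step must be buffered so that no free alkoxide sits next to the diaryl ether.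

**21 to 20.** The Cα–O bond is traced back to a Cα–B bond. This hands the stereochemical problem to boron chemistry, since the oxidation is stereoretentive; the oxidant only has to spare the benzyl ester.

**20 to 14 and 17.** The C3–Cα bond is cut. This is the most simplifying cut: it separates the whole chain, with its stereocentre, from an achiral biaryl ether, and the chain comes from a cheap diol. The forward step must form one enantiomer under reagent control and must tolerate an ester, which is why 14 carries a hindered benzyl ester and no free organolithium base may remain.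

**14 to 12 and 13.** The C3–B bond is cut to a C3–Br bond. The bromine is already present in the ring A starting material and survives all earlier steps. The borylation must leave the ester and both ethers intact.

**12 to 11 to 10.** The ester O–CH2Ph bond is cut, and the carboxyl carbon is taken back to the aldehyde level. The reason is that a formyl group activates the neighbouring C–F bond far better than a twisted ester, and an ester would also be exposed to hot phenoxide. The cost is two simple steps (oxidation, O-alkylation of the carboxylate).

**10 to 9 and 6.** The C6–O bond of the diaryl ether is cut. The two halves are of similar size and each is made in a few steps. The forward step is an addition–elimination in which a di-ortho-substituted phenoxide must attack; the ortho formyl group and fluoride as leaving group meet this demand.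

**9 to 7.** The C1–CHO bond is cut. The proton between fluorine and methoxy in 7 is the most acidic, so one directed metalation installs the C1 carbon. The base must not exchange the bromine.

**6 to 5 to 4 to 3 to 2 to 1.** Ring B is traced back by functional-group changes and one C–C bond (C6'–CH2) to a commercial phenol. The forward steps must formylate ortho to the phenol, exchange the methyl ether for a benzyl ether at the correct oxygen, and silylate the alcohol in the presence of the phenol.

**17 to 16 to 15.** The Si–O and carbamate C–O bonds are cut. The primary hydroxyl of 15 is acylated selectively and the tertiary one is then silylated. The carbamate serves both as the directing group for lithiation and as the leaving group.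

## Other disconnections considered

**Alternative 1:** The cut is through ring B itself, at C1'–C6' and C3'–C4'. In the forward step the aryloxyacetone A1 would condense twice with ethyl 2,4-dioxopentanoate A2: its OCH2 carbon with the keto ester carbonyl and its methyl group with the acetyl carbonyl. Loss of two molecules of water would then aromatise the ring to give A3.

- In its favour: no diaryl ether has to be forged between two crowded arenes, since a simple O-alkylation of a ring A phenol replaces it. The ring B phenol emerges unprotected, and the ring A carboxyl is carried as the free acid, so no ester on C1 has to be removed. On these three points the alternative is better than the chosen plan.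
- Against it: there are four possible pairings of nucleophilic and electrophilic sites, the methyl group of A1 is a weak nucleophile, and A2 can condense with itself. Afterwards the ring B ester must be reduced beside a free benzoic acid, and the dioxane must be opened with acid next to the ionisable benzylic C–O bond.
- Comparison: on stereochemistry the two plans are equal in effort (one asymmetric operation each), but here it has to be done earlier and carried through. On mechanism a condensation with uncertain regiocontrol stands against a stereospecific, reagent-controlled coupling. On step economy the end game is shorter (two steps against three), but the way to A1 is long, so no overall gain is expected.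

**Alternative 2:** The cut removes ring A, at C1–C2, C5–C6 and C2–C3, with C4–C5 made in the same operation. Irradiation of the diazoketone A4 would cause a Wolff rearrangement; the resulting ketene would add [2+2] to the aryl alkynyl ether A5, and 4π opening followed by 6π closure would give the phenol A6.

- In its favour: the substitution pattern of ring A is fixed unambiguously by the pericyclic sequence, the ether oxygen arrives on the alkyne so that no activated fluoroarene is needed, and the assembly is convergent. On regiochemical certainty for ring A it is the equal of the chosen plan.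
- Against it: A5 requires an ynol ether to be built on a hindered phenol, A4 is a sensitive diazoketone that already carries the stereocentre, and the photochemical step is hard to scale. After the annulation, an O-methylation, removal of the methoxybenzyl group, a two-stage oxidation to the acid and three deprotections (one acidic) remain.
- Comparison: the key step sets no stereocentre, whereas the chosen key step does. On step economy it is clearly longer after the key step (about seven steps against three).

**Alternative 3:** The cut is at C6–O and C1–CO2H. Fluoride would release an aryne from the silyl triflate A7; the cesium salt of 6 would add at the aryne carbon meta to the methoxy group, and the aryl anion ortho to it would be captured by carbon dioxide A8 to give the acid A9.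

- In its favour: two bonds, including the crowded ether bond and the carboxyl group, would form in one step, and the acid is obtained directly. On step economy at this stage it is better than the chosen plan (one step against steps 6 to 9), and it uses the same ring B phenol 6.
- Against it: the aryl anion can be protonated instead of carboxylated, A8 can reversibly carbonate the phenoxide and lower its reactivity, and the phenoxide is hindered. A7 needs several steps with the stereocentre already in place, and an acidic acetal cleavage stands at the end.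
- Comparison: on mechanism the oxygen-nucleophile variant of the three-component coupling is less secure than the boron chemistry of the chosen plan. The regiochemistry rests on the inductive effect of the methoxy group and is equal in reliability to the metalation used in the chosen plan. The stereocentre again needs a separate, earlier asymmetric step.

Key step: step 13

Remark: the connectivity and the descriptors of the precursor boronate, the benzylic boronate and the target agree with one another (R at Cα throughout). The changes made are in spectator groups only: a benzyl ester in place of a methyl ester, and a formyl group as activating group for the fluoride displacement.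

Remark: salts formed in the flask by simple O–H deprotonation (phenoxides, carboxylates) are treated as part of the conditions; carbon-centred organolithium intermediates and the boronate complex are numbered.

## Route

Step 1
Reactants: 1 2-methoxy-4-methylphenol (creosol)
Product: 2 2-hydroxy-3-methoxy-5-methylbenzaldehyde
Conditions: MgCl2, Et3N, (CH2O)n, MeCN, reflux; then 1 M HCl
Reagents that add atoms: paraformaldehyde (as formaldehyde), C=O
Why: Casnati–Skattebøl ortho-formylation: the magnesium phenoxide delivers formaldehyde to the only free position ortho to the hydroxyl (para is blocked by the methyl group), and a second formaldehyde oxidises the benzylic alkoxide to the aldehyde.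

Step 2
Reactants: 2 2-hydroxy-3-methoxy-5-methylbenzaldehyde
Product: 3 2,3-dihydroxy-5-methylbenzaldehyde
Conditions: BBr3, CH2Cl2, −78 °C to rt; then H2O
Reagents that add atoms: none
Why: Lewis-acid cleavage of the aryl methyl ether: BBr3 complexes the ether oxygen and bromide removes the methyl group by SN2 attack; the aldehyde is released unchanged on aqueous work-up.

Step 3
Reactants: 3 2,3-dihydroxy-5-methylbenzaldehyde
Product: 4 3-(benzyloxy)-2-hydroxy-5-methylbenzaldehyde
Conditions: KOt-Bu (2.1 equiv), DMSO, rt; BnBr (1.0 equiv); then aq. NH4Cl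
Reagents that add atoms: benzyl bromide, BrCc1ccccc1
Why: Williamson etherification of the dianion: the 2-oxide is delocalised into the formyl group and chelated, so the more basic 3-oxide should take the single equivalent of benzyl bromide.

Step 4
Reactants: 4 3-(benzyloxy)-2-hydroxy-5-methylbenzaldehyde
Product: 5 2-(benzyloxy)-6-(hydroxymethyl)-4-methylphenol
Conditions: NaBH4, MeOH, 0 °C
Reagents that add atoms: none
Why: Borohydride reduction of the aldehyde to the primary benzylic alcohol; the phenol and the benzyl ether are inert.

Step 5
Reactants: 5 2-(benzyloxy)-6-(hydroxymethyl)-4-methylphenol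
Product: 6 2-(benzyloxy)-4-methyl-6-({[tri(propan-2-yl)silyl]oxy}methyl)phenol
Conditions: i-Pr3SiCl (1.05 equiv), imidazole, CH2Cl2, 0 °C to rt
Reagents that add atoms: chlorotri(propan-2-yl)silane, CC(C)[Si](Cl)(C(C)C)C(C)C
Why: Chemoselective silylation: the bulky silyl chloride should react at the unhindered primary alcohol much faster than at the phenol, which has two ortho neighbours. Protecting before the ether synthesis also removes an alkoxide that could later attack ring A in a Smiles-type aryl transfer.

Step 6
Reactants: 7 2-bromo-5-fluoroanisole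
Product: 9 3-bromo-6-fluoro-2-methoxybenzaldehyde, via aryllithium 8 (not isolated)
Conditions: LiN(iPr)2, THF, −78 °C; DMF, −78 to 0 °C; aq. NH4Cl
Reagents that add atoms: N,N-dimethylformamide, CN(C)C=O; LiN(iPr)2, [Li]N(C(C)C)C(C)C (lithium of 8 only)
Why: Directed ortho-metalation: the proton between fluorine and methoxy is the most acidic, and the amide base does not exchange the bromine. At −78 °C the aryllithium should neither lose LiF nor allow bromine migration before DMF formylates it.

Step 7
Reactants: 9 3-bromo-6-fluoro-2-methoxybenzaldehyde; 6 2-(benzyloxy)-4-methyl-6-({[tri(propan-2-yl)silyl]oxy}methyl)phenol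
Product: 10 6-[2-(benzyloxy)-4-methyl-6-({[tri(propan-2-yl)silyl]oxy}methyl)phenoxy]-3-bromo-2-methoxybenzaldehyde
Conditions: K2CO3, DMF, 90 °C
Reagents that add atoms: none
Why: Nucleophilic aromatic substitution by addition–elimination: the ortho formyl group stabilises the Meisenheimer adduct far better than a twisted ester would, and fluoride is the best leaving group for this mechanism. The bromine, meta to the aldehyde, is not displaced.

Step 8
Reactants: 10 6-[2-(benzyloxy)-4-methyl-6-({[tri(propan-2-yl)silyl]oxy}methyl)phenoxy]-3-bromo-2-methoxybenzaldehyde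
Product: 11 6-[2-(benzyloxy)-4-methyl-6-({[tri(propan-2-yl)silyl]oxy}methyl)phenoxy]-3-bromo-2-methoxybenzoic acid
Conditions: NaClO2, NaH2PO4, 2-methylbut-2-ene, t-BuOH/THF/H2O, 0 °C to rt
Reagents that add atoms: sodium chlorite, [Na+].[O-]Cl=O
Why: Pinnick oxidation: chlorous acid converts the hindered aldehyde to the acid without touching the aryl bromide, silyl ether or benzyl ether. The alkene removes the hypochlorous acid that could chlorinate electron-rich ring B.

Step 9
Reactants: 11 6-[2-(benzyloxy)-4-methyl-6-({[tri(propan-2-yl)silyl]oxy}methyl)phenoxy]-3-bromo-2-methoxybenzoic acid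
Product: 12 benzyl 6-[2-(benzyloxy)-4-methyl-6-({[tri(propan-2-yl)silyl]oxy}methyl)phenoxy]-3-bromo-2-methoxybenzoate
Conditions: BnBr, K2CO3, DMF, rt
Reagents that add atoms: benzyl bromide, BrCc1ccccc1
Why: SN2 alkylation of the carboxylate at oxygen, which is insensitive to the two ortho substituents that would block esterification at the carbonyl. The benzyl ester is later removed by hydrogenolysis together with the ring B benzyl ether.

Step 10
Reactants: 12 benzyl 6-[2-(benzyloxy)-4-methyl-6-({[tri(propan-2-yl)silyl]oxy}methyl)phenoxy]-3-bromo-2-methoxybenzoate; 13 bis(pinacolato)diboron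
Product: 14 benzyl 6-[2-(benzyloxy)-4-methyl-6-({[tri(propan-2-yl)silyl]oxy}methyl)phenoxy]-2-methoxy-3-(4,4,5,5-tetramethyl-1,3,2-dioxaborolan-2-yl)benzoate
Conditions: PdCl2(dppf) (5 mol %), KOAc, 1,4-dioxane, 90 °C
Reagents that add atoms: none
Why: Miyaura borylation: zerovalent palladium inserts into the C3–Br bond, acetate assists transmetalation from 13, and reductive elimination gives the aryl boronate. KOAc is too weak a base to couple the product with remaining bromide, and the ester and ethers are inert.

Step 11
Reactants: 15 3-methylbutane-1,3-diol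
Product: 16 3-hydroxy-3-methylbutyl N,N-di(propan-2-yl)carbamate
Conditions: i-Pr2NCOCl, Et3N, CH2Cl2, reflux
Reagents that add atoms: N,N-di(propan-2-yl)carbamoyl chloride, CC(C)N(C(C)C)C(Cl)=O
Why: O-Acylation of the primary hydroxyl by the hindered carbamoyl chloride; the tertiary hydroxyl is too crowded to react.

Step 12
Reactants: 16 3-hydroxy-3-methylbutyl N,N-di(propan-2-yl)carbamate
Product: 17 3-methyl-3-[(triethylsilyl)oxy]butyl N,N-di(propan-2-yl)carbamate
Conditions: Et3SiOTf, 2,6-lutidine, CH2Cl2, 0 °C
Reagents that add atoms: triethylsilyl trifluoromethanesulfonate, CC[Si](CC)(CC)OS(=O)(=O)C(F)(F)F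
Why: Silylation of the tertiary alcohol with the reactive silyl triflate removes the acidic proton before the lithiation; the ether is cleaved by fluoride at the end.

Step 13
Reactants: 17 3-methyl-3-[(triethylsilyl)oxy]butyl N,N-di(propan-2-yl)carbamate; 14 benzyl 6-[2-(benzyloxy)-4-methyl-6-({[tri(propan-2-yl)silyl]oxy}methyl)phenoxy]-2-methoxy-3-(4,4,5,5-tetramethyl-1,3,2-dioxaborolan-2-yl)benzoate
Product: 20 benzyl 6-[2-(benzyloxy)-4-methyl-6-({[tri(propan-2-yl)silyl]oxy}methyl)phenoxy]-2-methoxy-3-{(1R)-3-methyl-1-(4,4,5,5-tetramethyl-1,3,2-dioxaborolan-2-yl)-3-[(triethylsilyl)oxy]butyl}benzoate, via lithiated carbamate 18 (not isolated), via boronate complex 19 (not isolated)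
Conditions: 17 (1.3 equiv), (−)-sparteine (1.3 equiv), s-BuLi (1.25 equiv), Et2O, −78 °C, 5 h; 14 (1.0 equiv), −78 °C, 1 h; MgBr2·OEt2, −78 °C to reflux; aq. NH4Cl
Reagents that add atoms: s-BuLi, [Li]C(C)CC (lithium of 18 and 19 only)
Why: This is a lithiation–borylation, a sparteine-mediated asymmetric deprotonation followed by a Matteson-type 1,2-metallate rearrangement; the closest known reaction type is the homologation of aryl pinacol boronates with sparteine-complexed lithiated primary alkyl carbamates. s-BuLi/(−)-sparteine removes the pro-S proton next to the carbamate oxygen and gives the chelated, configurationally stable (S)-organolithium 18. Boronate 14 traps it with retention to give complex 19, and on warming with MgBr2 the aryl group shifts from boron to carbon anti-periplanar to the leaving carbamate, with inversion at carbon, which forms the C3–Cα bond. No ring is closed. The configuration at Cα is set by the reagent alone: (S)-18, retention on borylation and inversion in the shift give (R)-20, and because boron ranks below both carbon neighbours while oxygen ranks above them, the later stereoretentive exchange of boron for oxygen again gives the R descriptor. The step needs chemoselectivity for boron over the benzyl ester and the benzylic C–H bonds; this is secured by the very fast complexation at −78 °C, by the two ortho substituents that shield the ester carbonyl, and by using less s-BuLi than carbamate so that no free alkyllithium meets 14. The aryl group migrates in preference to a pinacol oxygen because its ipso carbon is made electron-rich by the ortho methoxy and para aryloxy groups.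

Step 14
Reactants: 20 benzyl 6-[2-(benzyloxy)-4-methyl-6-({[tri(propan-2-yl)silyl]oxy}methyl)phenoxy]-2-methoxy-3-{(1R)-3-methyl-1-(4,4,5,5-tetramethyl-1,3,2-dioxaborolan-2-yl)-3-[(triethylsilyl)oxy]butyl}benzoate
Product: 21 benzyl 6-[2-(benzyloxy)-4-methyl-6-({[tri(propan-2-yl)silyl]oxy}methyl)phenoxy]-3-{(1R)-1-hydroxy-3-methyl-3-[(triethylsilyl)oxy]butyl}-2-methoxybenzoate
Conditions: NaBO3·4H2O, THF/H2O (1:1), rt
Reagents that add atoms: sodium perborate, [Na+].[Na+].O[B-]1(O)OO[B-](O)(O)OO1
Why: Peroxide oxidation of the C–B bond: the peroxo oxygen adds to boron and the benzylic carbon shifts from boron to oxygen with retention, so (R)-20 should give (R)-21. The weakly basic perborate spares the benzyl ester and both silyl ethers.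

Step 15
Reactants: 21 benzyl 6-[2-(benzyloxy)-4-methyl-6-({[tri(propan-2-yl)silyl]oxy}methyl)phenoxy]-3-{(1R)-1-hydroxy-3-methyl-3-[(triethylsilyl)oxy]butyl}-2-methoxybenzoate
Product: 22 benzyl 6-[2-(benzyloxy)-6-(hydroxymethyl)-4-methylphenoxy]-3-[(1R)-1,3-dihydroxy-3-methylbutyl]-2-methoxybenzoate
Conditions: Bu4NF, AcOH, THF, rt
Reagents that add atoms: none
Why: Fluoride-induced desilylation, driven by the strong Si–F bond, removes the primary and the tertiary silyl ether in one operation. Acetic acid buffers the alkoxides, so neither the benzyl ester nor the diaryl ether (Smiles-type aryl transfer) is endangered, and the stereocentre is not involved.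

Step 16
Reactants: 22 benzyl 6-[2-(benzyloxy)-6-(hydroxymethyl)-4-methylphenoxy]-3-[(1R)-1,3-dihydroxy-3-methylbutyl]-2-methoxybenzoate
Product: 23 3-[(1R)-1,3-dihydroxy-3-methylbutyl]-6-[2-hydroxy-6-(hydroxymethyl)-4-methylphenoxy]-2-methoxybenzoic acid
Conditions: H2 (1 atm), 10% Pd/C, EtOAc, rt
Reagents that add atoms: none
Why: Catalytic hydrogenolysis cleaves the benzyl ether and the benzyl ester in one neutral operation, regardless of the crowding around the carboxyl group. Benzylic alcohols are cleaved much more slowly in a neutral aprotic medium, so the reaction is stopped after uptake of two equivalents of hydrogen.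

## Compound list

1 | 2-methoxy-4-methylphenol (creosol) | COc1cc(C)ccc1O | starting material
2 | 2-hydroxy-3-methoxy-5-methylbenzaldehyde | COc1cc(C)cc(C=O)c1O | intermediate
3 | 2,3-dihydroxy-5-methylbenzaldehyde | Oc1cc(C)cc(C=O)c1O | intermediate
4 | 3-(benzyloxy)-2-hydroxy-5-methylbenzaldehyde | O=Cc1cc(C)cc(OCc2ccccc2)c1O | intermediate
5 | 2-(benzyloxy)-6-(hydroxymethyl)-4-methylphenol | OCc1cc(C)cc(OCc2ccccc2)c1O | intermediate
6 | 2-(benzyloxy)-4-methyl-6-({[tri(propan-2-yl)silyl]oxy}methyl)phenol | CC(C)[Si](OCc1cc(C)cc(OCc2ccccc2)c1O)(C(C)C)C(C)C | intermediate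
7 | 2-bromo-5-fluoroanisole (1-bromo-4-fluoro-2-methoxybenzene) | COc1cc(F)ccc1Br | starting material
8 | (3-bromo-6-fluoro-2-methoxyphenyl)lithium | [Li]c1c(F)ccc(Br)c1OC | intermediate
9 | 3-bromo-6-fluoro-2-methoxybenzaldehyde | COc1c(Br)ccc(F)c1C=O | intermediate
10 | 6-[2-(benzyloxy)-4-methyl-6-({[tri(propan-2-yl)silyl]oxy}methyl)phenoxy]-3-bromo-2-methoxybenzaldehyde | COc1c(Br)ccc(Oc2c(OCc3ccccc3)cc(C)cc2CO[Si](C(C)C)(C(C)C)C(C)C)c1C=O | intermediate
11 | 6-[2-(benzyloxy)-4-methyl-6-({[tri(propan-2-yl)silyl]oxy}methyl)phenoxy]-3-bromo-2-methoxybenzoic acid | COc1c(Br)ccc(Oc2c(OCc3ccccc3)cc(C)cc2CO[Si](C(C)C)(C(C)C)C(C)C)c1C(=O)O | intermediate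
12 | benzyl 6-[2-(benzyloxy)-4-methyl-6-({[tri(propan-2-yl)silyl]oxy}methyl)phenoxy]-3-bromo-2-methoxybenzoate | COc1c(Br)ccc(Oc2c(OCc3ccccc3)cc(C)cc2CO[Si](C(C)C)(C(C)C)C(C)C)c1C(=O)OCc1ccccc1 | intermediate
13 | bis(pinacolato)diboron | CC1(C)OB(OC1(C)C)B1OC(C)(C)C(C)(C)O1 | starting material
14 | benzyl 6-[2-(benzyloxy)-4-methyl-6-({[tri(propan-2-yl)silyl]oxy}methyl)phenoxy]-2-methoxy-3-(4,4,5,5-tetramethyl-1,3,2-dioxaborolan-2-yl)benzoate | COc1c(B2OC(C)(C)C(C)(C)O2)ccc(Oc2c(OCc3ccccc3)cc(C)cc2CO[Si](C(C)C)(C(C)C)C(C)C)c1C(=O)OCc1ccccc1 | intermediate
15 | 3-methylbutane-1,3-diol | CC(C)(O)CCO | starting material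
16 | 3-hydroxy-3-methylbutyl N,N-di(propan-2-yl)carbamate | CC(C)N(C(C)C)C(=O)OCCC(C)(C)O | intermediate
17 | 3-methyl-3-[(triethylsilyl)oxy]butyl N,N-di(propan-2-yl)carbamate | CC(C)N(C(C)C)C(=O)OCCC(C)(C)O[Si](CC)(CC)CC | intermediate
18 | (1S)-1-lithio-3-methyl-3-[(triethylsilyl)oxy]butyl N,N-di(propan-2-yl)carbamate as its (−)-sparteine complex | CC(C)N(C(C)C)C(=O)O[C@@H]([Li])CC(C)(C)O[Si](CC)(CC)CC | intermediate
19 | lithium {3-[(benzyloxy)carbonyl]-4-[2-(benzyloxy)-4-methyl-6-({[tri(propan-2-yl)silyl]oxy}methyl)phenoxy]-2-methoxyphenyl}{(1S)-1-[(dipropan-2-ylcarbamoyl)oxy]-3-methyl-3-[(triethylsilyl)oxy]butyl}(pinacolato)borate | [Li+].CC(C)N(C(C)C)C(=O)O[C@@H]([B-]1(OC(C)(C)C(C)(C)O1)c1c(OC)c(C(=O)OCc2ccccc2)c(Oc2c(OCc3ccccc3)cc(C)cc2CO[Si](C(C)C)(C(C)C)C(C)C)cc1)CC(C)(C)O[Si](CC)(CC)CC | intermediate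
20 | benzyl 6-[2-(benzyloxy)-4-methyl-6-({[tri(propan-2-yl)silyl]oxy}methyl)phenoxy]-2-methoxy-3-{(1R)-3-methyl-1-(4,4,5,5-tetramethyl-1,3,2-dioxaborolan-2-yl)-3-[(triethylsilyl)oxy]butyl}benzoate | O=C(OCc1ccccc1)c1c(OC)c([C@H](B2OC(C)(C)C(C)(C)O2)CC(C)(C)O[Si](CC)(CC)CC)ccc1Oc1c(OCc2ccccc2)cc(C)cc1CO[Si](C(C)C)(C(C)C)C(C)C | intermediate
21 | benzyl 6-[2-(benzyloxy)-4-methyl-6-({[tri(propan-2-yl)silyl]oxy}methyl)phenoxy]-3-{(1R)-1-hydroxy-3-methyl-3-[(triethylsilyl)oxy]butyl}-2-methoxybenzoate | O=C(OCc1ccccc1)c1c(OC)c([C@H](O)CC(C)(C)O[Si](CC)(CC)CC)ccc1Oc1c(OCc2ccccc2)cc(C)cc1CO[Si](C(C)C)(C(C)C)C(C)C | intermediate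
22 | benzyl 6-[2-(benzyloxy)-6-(hydroxymethyl)-4-methylphenoxy]-3-[(1R)-1,3-dihydroxy-3-methylbutyl]-2-methoxybenzoate | O=C(OCc1ccccc1)c1c(OC)c([C@H](O)CC(C)(C)O)ccc1Oc1c(OCc2ccccc2)cc(C)cc1CO | intermediate
23 | 3-[(1R)-1,3-dihydroxy-3-methylbutyl]-6-[2-hydroxy-6-(hydroxymethyl)-4-methylphenoxy]-2-methoxybenzoic acid | COc1c([C@H](O)CC(C)(C)O)ccc(Oc2c(O)cc(C)cc2CO)c1C(=O)O | target

## Step count and least certain steps

Total step count: 16. Longest linear sequence: 13 steps (steps 1 to 5, 7 to 10 and 13 to 16). Should 2 or 9 be obtainable from a supplier, step 1 or step 6 falls away.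

**Step 13 (key step).** The most likely failure is loss of conversion. The lithiated carbamate may attack the benzyl ester or a benzylic C–H bond instead of boron, or complexation with the ortho-substituted boronate may be slow, so that the organolithium decomposes on warming. Loss of enantiopurity is less likely, because each stage after the deprotonation is stereospecific.

Fallback, leaving the route at 12 and returning at 22: an aryl ketone is built and reduced asymmetrically.
- Stille coupling of 12 with tributyl(1-ethoxyethenyl)stannane (PdCl2(PPh3)2, toluene, 100 °C) would give the enol ether benzyl 6-[2-(benzyloxy)-4-methyl-6-({[tri(propan-2-yl)silyl]oxy}methyl)phenoxy]-3-(1-ethoxyethenyl)-2-methoxybenzoate F1.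
- Brief treatment with dilute HCl in THF would hydrolyse it to the methyl ketone benzyl 3-acetyl-6-[2-(benzyloxy)-4-methyl-6-({[tri(propan-2-yl)silyl]oxy}methyl)phenoxy]-2-methoxybenzoate F2.
- The lithium enolate of F2 (LiN(iPr)2, THF, −78 °C) would add to acetone to give the aldol benzyl 6-[2-(benzyloxy)-4-methyl-6-({[tri(propan-2-yl)silyl]oxy}methyl)phenoxy]-3-(3-hydroxy-3-methylbutanoyl)-2-methoxybenzoate F3.
- Noyori–Ikariya transfer hydrogenation with RuCl[(R,R)-TsDPEN](p-cymene) in HCO2H/Et3N, the ligand enantiomer that delivers (R)-1-arylalkanols from aryl alkyl ketones, would give the diol benzyl 6-[2-(benzyloxy)-4-methyl-6-({[tri(propan-2-yl)silyl]oxy}methyl)phenoxy]-3-[(1R)-1,3-dihydroxy-3-methylbutyl]-2-methoxybenzoate F4.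
- Bu4NF/AcOH would then remove the silyl group and give 22.

**Step 3.** The risk is alkylation at the wrong oxygen or double alkylation, because the selectivity rests only on the different nucleophilicity of the two oxides. Fallback, from 3 back to 4: exhaustive benzylation (BnBr in excess, K2CO3, DMF) would give 2,3-bis(benzyloxy)-5-methylbenzaldehyde F5. Chelation-controlled cleavage with MgBr2·OEt2 in toluene/Et2O at reflux would then remove only the benzyl ether ortho to the formyl group and return 4.

**Step 5.** The risk is competing silylation of the phenol, since phenols are good partners for silyl chlorides and the selectivity is purely steric. Fallback, from 5 back to 6: both hydroxyls are silylated with i-Pr3SiOTf and 2,6-lutidine to give [2-(benzyloxy)-4-methyl-6-({[tri(propan-2-yl)silyl]oxy}methyl)phenoxy]tri(propan-2-yl)silane F6. The much more base-labile aryl silyl ether is then cleaved alone with Cs2CO3 in DMF/H2O to return 6.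

**Step 16.** The risk is over-reduction: hydrogenolysis of a benzylic C–OH bond, most likely at the ring A carbinol, which is activated by the ortho methoxy and para aryloxy groups, once the benzyl groups are gone and the product acid makes the medium slightly acidic. Fallback, from 21 to 23: the order of the last two operations is reversed. Hydrogenolysis of 21 (H2, 10% Pd/C, EtOAc) while the ring B hydroxymethyl group is still silylated and the carbinol is shielded by the neighbouring silyl ether would give 6-[2-hydroxy-4-methyl-6-({[tri(propan-2-yl)silyl]oxy}methyl)phenoxy]-3-{(1R)-1-hydroxy-3-methyl-3-[(triethylsilyl)oxy]butyl}-2-methoxybenzoic acid F7. Buffered fluoride (Bu4NF/AcOH, THF) would then remove both silyl groups and give 23.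

## Further compounds

F1 | step 13 | benzyl 6-[2-(benzyloxy)-4-methyl-6-({[tri(propan-2-yl)silyl]oxy}methyl)phenoxy]-3-(1-ethoxyethenyl)-2-methoxybenzoate | CCOC(=C)c1ccc(Oc2c(OCc3ccccc3)cc(C)cc2CO[Si](C(C)C)(C(C)C)C(C)C)c(C(=O)OCc2ccccc2)c1OC
F2 | step 13 | benzyl 3-acetyl-6-[2-(benzyloxy)-4-methyl-6-({[tri(propan-2-yl)silyl]oxy}methyl)phenoxy]-2-methoxybenzoate | CC(=O)c1ccc(Oc2c(OCc3ccccc3)cc(C)cc2CO[Si](C(C)C)(C(C)C)C(C)C)c(C(=O)OCc2ccccc2)c1OC
F3 | step 13 | benzyl 6-[2-(benzyloxy)-4-methyl-6-({[tri(propan-2-yl)silyl]oxy}methyl)phenoxy]-3-(3-hydroxy-3-methylbutanoyl)-2-methoxybenzoate | CC(C)(O)CC(=O)c1ccc(Oc2c(OCc3ccccc3)cc(C)cc2CO[Si](C(C)C)(C(C)C)C(C)C)c(C(=O)OCc2ccccc2)c1OC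
F4 | step 13 | benzyl 6-[2-(benzyloxy)-4-methyl-6-({[tri(propan-2-yl)silyl]oxy}methyl)phenoxy]-3-[(1R)-1,3-dihydroxy-3-methylbutyl]-2-methoxybenzoate | O=C(OCc1ccccc1)c1c(OC)c([C@H](O)CC(C)(C)O)ccc1Oc1c(OCc2ccccc2)cc(C)cc1CO[Si](C(C)C)(C(C)C)C(C)C
F5 | step 3 | 2,3-bis(benzyloxy)-5-methylbenzaldehyde | O=Cc1cc(C)cc(OCc2ccccc2)c1OCc1ccccc1
F6 | step 5 | [2-(benzyloxy)-4-methyl-6-({[tri(propan-2-yl)silyl]oxy}methyl)phenoxy]tri(propan-2-yl)silane | CC(C)[Si](OCc1cc(C)cc(OCc2ccccc2)c1O[Si](C(C)C)(C(C)C)C(C)C)(C(C)C)C(C)C
F7 | step 16 | 6-[2-hydroxy-4-methyl-6-({[tri(propan-2-yl)silyl]oxy}methyl)phenoxy]-3-{(1R)-1-hydroxy-3-methyl-3-[(triethylsilyl)oxy]butyl}-2-methoxybenzoic acid | COc1c([C@H](O)CC(C)(C)O[Si](CC)(CC)CC)ccc(Oc2c(O)cc(C)cc2CO[Si](C(C)C)(C(C)C)C(C)C)c1C(=O)O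
A1 | alternative 1 | 2-methoxy-6-(2-oxopropoxy)-3-[(4R)-2,2,6,6-tetramethyl-1,3-dioxan-4-yl]benzoic acid | COc1c([C@H]2CC(C)(C)OC(C)(C)O2)ccc(OCC(C)=O)c1C(=O)O
A2 | alternative 1 | ethyl 2,4-dioxopentanoate | CCOC(=O)C(=O)CC(C)=O
A3 | alternative 1 | 6-[2-(ethoxycarbonyl)-6-hydroxy-4-methylphenoxy]-2-methoxy-3-[(4R)-2,2,6,6-tetramethyl-1,3-dioxan-4-yl]benzoic acid | COc1c([C@H]2CC(C)(C)OC(C)(C)O2)ccc(Oc2c(O)cc(C)cc2C(=O)OCC)c1C(=O)O
A4 | alternative 2 | (3E)-1-diazo-4-[(4R)-2,2,6,6-tetramethyl-1,3-dioxan-4-yl]but-3-en-2-one | [N-]=[N+]=CC(=O)/C=C/[C@H]1CC(C)(C)OC(C)(C)O1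
A5 | alternative 2 | {[3-(benzyloxy)-2-({3-[(4-methoxybenzyl)oxy]prop-1-yn-1-yl}oxy)-5-methylbenzyl]oxy}tri(propan-2-yl)silane | COc1ccc(COCC#COc2c(OCc3ccccc3)cc(C)cc2CO[Si](C(C)C)(C(C)C)C(C)C)cc1
A6 | alternative 2 | 3-[2-(benzyloxy)-4-methyl-6-({[tri(propan-2-yl)silyl]oxy}methyl)phenoxy]-2-{[(4-methoxybenzyl)oxy]methyl}-6-[(4R)-2,2,6,6-tetramethyl-1,3-dioxan-4-yl]phenol | COc1ccc(COCc2c(O)c([C@H]3CC(C)(C)OC(C)(C)O3)ccc2Oc2c(OCc3ccccc3)cc(C)cc2CO[Si](C(C)C)(C(C)C)C(C)C)cc1
A7 | alternative 3 | 2-methoxy-3-[(4R)-2,2,6,6-tetramethyl-1,3-dioxan-4-yl]-6-(trimethylsilyl)phenyl trifluoromethanesulfonate | COc1c([C@H]2CC(C)(C)OC(C)(C)O2)ccc([Si](C)(C)C)c1OS(=O)(=O)C(F)(F)F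
A8 | alternative 3 | carbon dioxide | O=C=O
A9 | alternative 3 | 6-[2-(benzyloxy)-4-methyl-6-({[tri(propan-2-yl)silyl]oxy}methyl)phenoxy]-2-methoxy-3-[(4R)-2,2,6,6-tetramethyl-1,3-dioxan-4-yl]benzoic acid | COc1c([C@H]2CC(C)(C)OC(C)(C)O2)ccc(Oc2c(OCc3ccccc3)cc(C)cc2CO[Si](C(C)C)(C(C)C)C(C)C)c1C(=O)O
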